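## Retrosynthetic overview
1. 23 ⇐ 21: the 12E-alkene is carried as a 12-yne until both rings are closed, and a net trans-hydrogenation comes last.
2. 21 ⇐ 18: one cationic cascade on the open C22 chain, mirroring the proposed oxylipin biogenesis. The activated 10,11-epoxide is attacked at C10 by C8 (cyclopropane, ring 1). The resulting C7 cyclopropylcarbinyl cation is captured by the C1 carboxyl (oxocan-2-one, ring 2).
3. 18 ⇐ 9 + 14: acetylide addition to an α-chloroaldehyde, then anti-chlorohydrin → trans-epoxide.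
4. 9 ⇐ cycloheptene: unsymmetrical ozonolysis, vinyl addition, Claisen rearrangement (7E), organocatalytic chlorination (C10).
5. 14 ⇐ (3Z,6Z)-nonadienol: oxidation, catalytic asymmetric alkynylation (C14).

Assumption: docosanoid numbering is used throughout (C1 = lactone C=O, C22 = CH3). The SMILES decodes as 7R,8R,10R,11R,12E,14S,16Z,19Z. One step means one operation sequence that ends in an isolated product.

## Route

Step 1
Reactants: 1 cycloheptene
Product: 3 methyl 7-oxoheptanoate, via methoxy hydroperoxide 2 (not isolated)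
Conditions: O3, NaHCO3, CH2Cl2–MeOH 5:1, −78 °C; then Ac2O, Et3N, CH2Cl2, 0 °C → rt
Reagents that add atoms: ozone [O-][O+]=O; methanol CO
Why: Criegee ozonolysis in methanol traps the carbonyl-oxide terminus as the α-methoxy hydroperoxide and Ac2O/Et3N dehydrates it to the methyl ester, which differentiates the two ends (unsymmetrical ozonolysis of a cycloalkene) without forming a stereocentre.

Step 2
Reactants: 3 methyl 7-oxoheptanoate; 4 vinylmagnesium bromide
Product: 5 methyl 7-hydroxynon-8-enoate (racemic)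
Conditions: CH2=CHMgBr (1.05 equiv), THF, −78 °C; aqueous work-up
Reagents that add atoms: vinylmagnesium bromide (4) C=C[Mg]Br
Why: Grignard 1,2-addition in which the aldehyde outruns the methyl ester at −78 °C, and the racemic carbinol centre is erased in step 3.

Step 3
Reactants: 5 methyl 7-hydroxynon-8-enoate; 6 butyl vinyl ether
Product: 8 methyl (7E)-11-oxoundec-7-enoate, via allyl vinyl ether 7 (not isolated)
Conditions: n-BuOCH=CH2 (excess), Pd(OCOCF3)2/4,7-diphenyl-1,10-phenanthroline (1 mol %), Et3N (cat.), 75 °C; evaporate; o-xylene, 140 °C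
Reagents that add atoms: butyl vinyl ether (6) C=COCCCC
Why: Pd(II) transvinylation followed by aliphatic Claisen [3,3] rearrangement through a chair with the ester chain equatorial sets the 7E-alkene (about 9:1, Z-isomer removed on AgNO3–silica) and gives the γ,δ-unsaturated aldehyde.

Step 4
Reactants: 8 methyl (7E)-11-oxoundec-7-enoate
Product: 9 methyl (7E,10S)-10-chloro-11-oxoundec-7-enoate
Conditions: NCS (1.3 equiv), (2R,5R)-2,5-diphenylpyrrolidine (10 mol %), CH2Cl2, 0 °C → rt; pentane, filter, use crude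
Reagents that add atoms: N-chlorosuccinimide O=C1CCC(=O)N1Cl
Why: Enamine-catalysed electrophilic α-chlorination of an aldehyde, in which this antipode of the C2-symmetric amine gives the (S)-chloride (about 90–95 % ee, both antipodes are sold), alkene and ester are inert to NCS, and crude use avoids epimerisation.

Step 5
Reactants: 10 (3Z,6Z)-nona-3,6-dien-1-ol
Product: 11 (3Z,6Z)-nona-3,6-dienal
Conditions: Dess–Martin periodinane, NaHCO3, CH2Cl2, 0 °C; short silica plug, use at once
Reagents that add atoms: none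
Why: Buffered Dess–Martin oxidation is neutral and fast, so the β,γ-Z-alkene does not move into conjugation.

Step 6
Reactants: 11 (3Z,6Z)-nona-3,6-dienal; 12 trimethylsilylacetylene
Product: 14 (3S,5Z,8Z)-undeca-5,8-dien-1-yn-3-ol, via C-silyl alkynol 13 (not isolated)
Conditions: 12, Et2Zn, PhMe, reflux; (R)-BINOL (20 mol %), Ti(OiPr)4 (50 mol %), Et2O, rt; 11, 0 °C → rt; aqueous work-up; K2CO3, MeOH, rt
Reagents that add atoms: trimethylsilylacetylene (12) C#C[Si](C)(C)C
Why: The amine-free BINOL–Ti(IV)-catalysed alkynylzinc addition tolerates unbranched enolisable aldehydes and with (R)-BINOL delivers the alkynyl group to the Re face, setting 14S, after which K2CO3/MeOH cleaves the C–Si bond.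

Step 7
Reactants: 14 (3S,5Z,8Z)-undeca-5,8-dien-1-yn-3-ol; 9 methyl (7E,10S)-10-chloro-11-oxoundec-7-enoate
Product: 18 (7E,10R,11R,14S,16Z,19Z)-10,11-epoxy-14-hydroxydocosa-7,16,19-trien-12-ynoic acid, via dilithio alkynolate 15 (not isolated), via anti-chlorohydrin ester 16 (not isolated), via epoxy methyl ester 17 (not isolated)
Conditions: 14 (1.2 equiv), n-BuLi (2.0 equiv per 14), THF, −78 → −20 °C; 9, −78 °C; then KOH, MeOH–H2O, rt; cold aq KHSO4 to pH 4–5
Reagents that add atoms: potassium hydroxide [K+].[OH-]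
Why: The lithium acetylide adds to the α-chloroaldehyde under Cornforth control to give the 10,11-anti chlorohydrin (sets 11R, about 10:1), and hydroxide then closes it by internal SN2 with inversion at C10 to the trans-(10R,11R)-epoxide and saponifies the ester in the same flask, so the minor enantiomers of 9 and 14 end up as separable diastereomers.

Step 8
Reactants: 18 (7E,10R,11R,14S,16Z,19Z)-10,11-epoxy-14-hydroxydocosa-7,16,19-trien-12-ynoic acid
Product: 21 (8R)-8-[(1R,2R)-2-[(1S,4S,6Z,9Z)-1,4-dihydroxydodeca-6,9-dien-2-yn-1-yl]cyclopropyl]oxocan-2-one, via bis-silylated epoxy acid 19 (not isolated), via bis-TMS ether lactone 20 (not isolated)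
Conditions: Me3SiNTf2 (2.2 equiv), 2,6-di-tert-butyl-4-methylpyridine (2.1 equiv), CH2Cl2 (1 mM), −78 °C, 1 h; aq NaHCO3; then citric acid, MeOH, 0 °C
Reagents that add atoms: none
Why: Proposed new method: after in-situ silylation of CO2H and 14-OH, Me3Si+ activates the oxirane, which the homoallylic 7E-alkene opens at C10 with inversion (an alkyne at C11, unlike an alkene, does not labilise the C11–O bond) to give the trans-cyclopropane and a bisected, rotationally locked C7 cyclopropylcarbinyl cation; the silyl carboxylate captures this cation anti to the new C8–C10 bond with release of Me3Si+ as chain carrier, so that 10R, 8R and 7R all derive from the epoxide and the E-geometry (anti addition to a 7Z-alkene would give the 7-epimer), C11 is retained and masked as its silyl ether at birth, NTf2− is too weakly nucleophilic to intercept the cation, and 1 mM dilution suppresses oligomers; the closest known reaction types are Lewis-acid epoxide-initiated homoallyl → cyclopropylcarbinyl cyclisation with δ-lactone capture, the i-steroid solvolysis (anti addition) and medium-ring halolactonisation.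

Step 9
Reactants: 21 (8R)-8-[(1R,2R)-2-[(1S,4S,6Z,9Z)-1,4-dihydroxydodeca-6,9-dien-2-yn-1-yl]cyclopropyl]oxocan-2-one
Product: 23 (8R)-8-[(1R,2R)-2-[(1R,2E,4S,6Z,9Z)-1,4-dihydroxydodeca-2,6,9-trien-1-yl]cyclopropyl]oxocan-2-one (target), via Z-vinylsilane 22 (not isolated)
Conditions: (EtO)3SiH, [Cp*Ru(MeCN)3]PF6 (5 mol %), CH2Cl2, 0 °C → rt; then AgF, THF–MeOH–H2O, rt, dark
Reagents that add atoms: none
Why: Cp*Ru-catalysed trans-hydrosilylation followed by fluoride-mediated protodesilylation with retention is a net anti addition of H2 that gives only the 12E-alkene (the 13-silyl regioisomer converges), leaves lactone, cyclopropane and skipped Z,Z-diene alone, and touches no stereocentre.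

## Compound list
1 | cycloheptene | C1=CCCCCC1 | starting material
2 | 7-hydroperoxy-7-methoxyheptanal | O=CCCCCCC(OC)OO | intermediate
3 | methyl 7-oxoheptanoate | O=CCCCCCC(=O)OC | intermediate
4 | vinylmagnesium bromide | C=C[Mg]Br | starting material
5 | methyl 7-hydroxynon-8-enoate (racemic) | C=CC(O)CCCCCC(=O)OC | intermediate
6 | butyl vinyl ether | C=COCCCC | starting material
7 | methyl 7-(vinyloxy)non-8-enoate (racemic) | C=COC(C=C)CCCCCC(=O)OC | intermediate
8 | methyl (7E)-11-oxoundec-7-enoate | O=CCC/C=C/CCCCCC(=O)OC | intermediate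
9 | methyl (7E,10S)-10-chloro-11-oxoundec-7-enoate | O=C[C@@H](Cl)C/C=C/CCCCCC(=O)OC | intermediate
10 | (3Z,6Z)-nona-3,6-dien-1-ol | CC/C=C\C/C=C\CCO | starting material
11 | (3Z,6Z)-nona-3,6-dienal | CC/C=C\C/C=C\CC=O | intermediate
12 | trimethylsilylacetylene | C#C[Si](C)(C)C | starting material
13 | (3S,5Z,8Z)-1-(trimethylsilyl)undeca-5,8-dien-1-yn-3-ol | CC/C=C\C/C=C\C[C@H](O)C#C[Si](C)(C)C | intermediate
14 | (3S,5Z,8Z)-undeca-5,8-dien-1-yn-3-ol | CC/C=C\C/C=C\C[C@H](O)C#C | intermediate
15 | O,C-dilithio derivative of 14 | CC/C=C\C/C=C\C[C@H](O[Li])C#C[Li] | intermediate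
16 | methyl (7E,10S,11R,14S,16Z,19Z)-10-chloro-11,14-dihydroxydocosa-7,16,19-trien-12-ynoate | CC/C=C\C/C=C\C[C@H](O)C#C[C@@H](O)[C@@H](Cl)C/C=C/CCCCCC(=O)OC | intermediate
17 | methyl (7E,10R,11R,14S,16Z,19Z)-10,11-epoxy-14-hydroxydocosa-7,16,19-trien-12-ynoate | CC/C=C\C/C=C\C[C@H](O)C#C[C@H]1O[C@@H]1C/C=C/CCCCCC(=O)OC | intermediate
18 | (7E,10R,11R,14S,16Z,19Z)-10,11-epoxy-14-hydroxydocosa-7,16,19-trien-12-ynoic acid | CC/C=C\C/C=C\C[C@H](O)C#C[C@H]1O[C@@H]1C/C=C/CCCCCC(=O)O | intermediate
19 | trimethylsilyl ester and 14-O-trimethylsilyl ether of 18 | CC/C=C\C/C=C\C[C@H](O[Si](C)(C)C)C#C[C@H]1O[C@@H]1C/C=C/CCCCCC(=O)O[Si](C)(C)C | intermediate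
20 | 11,14-bis(trimethylsilyl) ether of 21 | CC/C=C\C/C=C\C[C@H](O[Si](C)(C)C)C#C[C@@H](O[Si](C)(C)C)[C@@H]1C[C@H]1[C@H]1CCCCCC(=O)O1 | intermediate
21 | (8R)-8-[(1R,2R)-2-[(1S,4S,6Z,9Z)-1,4-dihydroxydodeca-6,9-dien-2-yn-1-yl]cyclopropyl]oxocan-2-one | CC/C=C\C/C=C\C[C@H](O)C#C[C@@H](O)[C@@H]1C[C@H]1[C@H]1CCCCCC(=O)O1 | intermediate
22 | (12Z)-12-(triethoxysilyl) derivative of 23 (Si cis to C14; 12-silyl regioisomer shown) | CC/C=C\C/C=C\C[C@H](O)/C=C(/[C@@H](O)[C@@H]1C[C@H]1[C@H]1CCCCCC(=O)O1)[Si](OCC)(OCC)OCC | intermediate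
23 | (8R)-8-[(1R,2R)-2-[(1R,2E,4S,6Z,9Z)-1,4-dihydroxydodeca-2,6,9-trien-1-yl]cyclopropyl]oxocan-2-one | CC/C=C\C/C=C\C[C@H](O)/C=C/[C@@H](O)[C@@H]1C[C@H]1[C@H]1CCCCCC(=O)O1 | target

## Step count
Total steps: 9. Longest linear sequence: 7 (steps 1–4, 7–9).

## The three steps most likely to fail

**Step 8.** The eight-membered capture may lose to several competing paths:
- proton loss from the cation or oligomerisation;
- attack on the other face of C7;
- a cis-cyclopropane that collapses to a 3-oxabicyclo[3.1.0]hexane;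
- opening of the epoxide at the propargylic carbon C11.

The fallback separates the two ring closures.
- It sets out from 17, which is isolated when 16 is closed with K2CO3/MeOH instead of KOH.
- Et3SiOTf and 2,6-di-tert-butyl-4-methylpyridine in CH2Cl2 at −78 °C, with a tenfold excess of triethylsilyl acetate, run the same epoxide-initiated cyclopropanation. External acetate takes the C7 cation and gives the C7-acetate bis-TES ether methyl ester F1.
- LiOH in THF–H2O cleaves both esters to the 7-hydroxy seco acid F2.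
- MNBA/DMAP (Shiina lactonisation) at high dilution closes the oxocanone to the bis-TES ether lactone F3.
- HF·pyridine in THF at 0 °C comes back to the route at 21.

**Step 6.** Aldehyde 11 may slip into conjugation or enolise, and the ee on an unbranched aldehyde may be only moderate. The fallback replaces asymmetric catalysis by resolution.
- It sets out from 11. Ethynylmagnesium bromide in THF at −78 °C gives the racemic alkynol F4.
- CAL-B with vinyl acetate in hexane acylates the S-enantiomer (ethynyl is the medium group in the Kazlauskas model) to the (S)-acetate F5.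
- F5 is separated from the unreacted R-alcohol and methanolysed with K2CO3/MeOH, coming back at 14.

**Step 9.** The Ru cation may bind or isomerise the skipped diene, or protodesilylation between two carbinols may be sluggish. The fallback swaps hydrometalation for an electron-transfer reduction. It sets out from 21 and comes back directly at 23. CrSO4 in DMF–H2O at rt under argon reduces 2-yne-1,4-diols to E-2-ene-1,4-diols with hydroxyl assistance and ignores isolated alkenes and esters. The time is kept short and the medium buffered to protect the C11 carbinol. No new compound is made (F0).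

## Further compounds
F1 | step 8 | methyl (7R)-7-acetoxy-7-[(1R,2R)-2-[(1S,4S,6Z,9Z)-1,4-bis(triethylsilyloxy)dodeca-6,9-dien-2-yn-1-yl]cyclopropyl]heptanoate | CC/C=C\C/C=C\C[C@H](O[Si](CC)(CC)CC)C#C[C@@H](O[Si](CC)(CC)CC)[C@@H]1C[C@H]1[C@H](OC(C)=O)CCCCCC(=O)OC
F2 | step 8 | (7R)-7-hydroxy-7-[(1R,2R)-2-[(1S,4S,6Z,9Z)-1,4-bis(triethylsilyloxy)dodeca-6,9-dien-2-yn-1-yl]cyclopropyl]heptanoic acid | CC/C=C\C/C=C\C[C@H](O[Si](CC)(CC)CC)C#C[C@@H](O[Si](CC)(CC)CC)[C@@H]1C[C@H]1[C@H](O)CCCCCC(=O)O
F3 | step 8 | (8R)-8-[(1R,2R)-2-[(1S,4S,6Z,9Z)-1,4-bis(triethylsilyloxy)dodeca-6,9-dien-2-yn-1-yl]cyclopropyl]oxocan-2-one | CC/C=C\C/C=C\C[C@H](O[Si](CC)(CC)CC)C#C[C@@H](O[Si](CC)(CC)CC)[C@@H]1C[C@H]1[C@H]1CCCCCC(=O)O1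
F4 | step 6 | (5Z,8Z)-undeca-5,8-dien-1-yn-3-ol (racemic) | CC/C=C\C/C=C\CC(O)C#C
F5 | step 6 | (3S,5Z,8Z)-undeca-5,8-dien-1-yn-3-yl acetate | CC/C=C\C/C=C\C[C@H](OC(C)=O)C#C
F0 | step 9 | none | none
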